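**Assumptions:** The target has no stereocentre (it is achiral and its SMILES carries no stereo descriptors), so no stereocontrol is needed. It is delivered as the free aryl hydrogen sulfate, as drawn. Compounds 1, 5 and 8 are taken as catalogue compounds. This route has not been run; steps 3 and 4 are the untested ones.

## Retrosynthetic overview

1. Last bond: O-sulfation of the ring-A phenol, which is carried as its methyl ether until both diaryl ethers are in place.
2. Ring B–O–ring C ether and the ring-C C–I bond are made together: I→O 1,4-aryl shift in an ortho-hydroxy diaryliodonium, with the ring-B carbon acting as an aryl-cation equivalent on iodine(III) towards the ring-C phenoxide.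
3. Ring A–O–ring B ether and the ring-B C–I bond are made together by the same shift, in the iodonium phenolate from the ring-A ArI(OAc)2 and 3,4,5-tribromophenol. One iodine atom is relayed A → B → C and ends as the iodine of the target.
4. The ring-A aryl iodide comes from 2,4-dibromo-6-methoxyaniline by Sandmeyer iodination.
5. No ring is built. The target has no C–C bond outside its three benzene rings, so the strategic bonds are the two C–O bonds, each made with polarity reversal at an arene carbon. Assembly order: A, then A–O–B, then A–O–B–O–C.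

## Route

**Step 1**
Reactants: 1 2,4-dibromo-6-methoxyaniline
Product: 3 1,5-dibromo-2-iodo-3-methoxybenzene, via arenediazonium hydrogen sulfate 2 (not isolated)
Conditions: NaNO2, H2SO4, AcOH/H2O, 0–5 °C; then KI, H2O, 0 °C → rt
Reagents that add atoms: potassium iodide, [K+].[I-] (I of 3); sodium nitrite, [Na+].[O-]N=O (its N stays only in intermediate 2); sulfuric acid, OS(=O)(=O)O (counter-ion of 2 only)
Why: Sandmeyer-type iodo-dediazoniation (iodide reduces the diazonium without copper), which places iodine exactly at the former amine carbon between OMe and Br.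

**Step 2**
Reactants: 3 1,5-dibromo-2-iodo-3-methoxybenzene
Product: 4 1,5-dibromo-2-(diacetoxy-λ3-iodanyl)-3-methoxybenzene
Conditions: mCPBA (1.3 equiv), AcOH, 55 °C
Reagents that add atoms: acetic acid, CC(=O)O
Why: Peracid oxidation of an iodoarene to its (diacetoxyiodo)arene in acetic acid, which tolerates ortho substituents and halogenated rings; the dibrominated anisole ring is too deactivated to be oxidised.

**Step 3**
Reactants: 4 1,5-dibromo-2-(diacetoxy-λ3-iodanyl)-3-methoxybenzene; 5 3,4,5-tribromophenol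
Product: 7 1,2,3-tribromo-5-(2,4-dibromo-6-methoxyphenoxy)-4-iodobenzene, via aryliodonium phenolate 6 (not isolated)
Conditions: KOH (2 equiv), MeOH, 0 °C; then solvent switch to MeCN, 80 °C
Reagents that add atoms: none
Why: Iodonium ylide formation of an electron-poor phenol (acidity close to 4-cyanophenol, two equivalent ortho carbons, para blocked) followed by the thermal I→O 1,4-aryl migration of aryliodonium phenolates (Smiles-type ligand coupling), in which the phenoxide attacks the ipso carbon activated by ortho/para Br and the iodine stays ortho on ring B.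

**Step 4**
Reactants: 7 1,2,3-tribromo-5-(2,4-dibromo-6-methoxyphenoxy)-4-iodobenzene; 8 (5-bromo-2-hydroxyphenyl)boronic acid
Product: 12 1,2,3-tribromo-4-(4-bromo-2-iodophenoxy)-5-(2,4-dibromo-6-methoxyphenoxy)benzene, via Koser-type hydroxy(tosyloxy)iodane 9 (not isolated), via ortho-hydroxy diaryliodonium tosylate 10 (not isolated), via iodonium phenolate zwitterion 11 (not isolated)
Conditions: mCPBA (1.05 equiv), TsOH·H2O, CH2Cl2/CF3CH2OH, rt → 40 °C; then 8, CH2Cl2, −30 °C → rt; concentrate; Cs2CO3, MeCN, rt → 50 °C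
Reagents that add atoms: p-toluenesulfonic acid, Cc1ccc(S(=O)(=O)O)cc1 (tosylate stays only in 9 and 10); mCPBA, OOC(=O)c1cccc(Cl)c1 (its oxygen stays only as I–OH of 9)
Why: Proposed new method: the aryl iodide is oxidised to a Koser-type λ3-iodane, ipso-substitution of the C–B bond ortho to the free OH gives the ortho-hydroxy diaryliodonium (closest known: regiospecific diaryliodonium synthesis from ArI(OH)OTs and arylboronic acids), and deprotonation triggers an intramolecular I→O 1,4-aryl shift through a five-membered spiro transition state (closest known: base-induced aryl migration of ortho-oxygenated diaryliodonium salts and the thermal rearrangement of aryliodonium phenolates to 2-iodophenyl aryl ethers), so the ring-B carbon reacts as an aryl-cation equivalent, the departing iodine lands ortho to oxygen on ring C where the target needs it, and the migrating aryl has no ortho hydrogen so aryne formation is shut off.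

**Step 5**
Reactants: 12 1,2,3-tribromo-4-(4-bromo-2-iodophenoxy)-5-(2,4-dibromo-6-methoxyphenoxy)benzene
Product: 14 3,5-dibromo-2-[3,4,5-tribromo-2-(4-bromo-2-iodophenoxy)phenoxy]phenol, via aryloxydibromoborane 13 (not isolated)
Conditions: BBr3, CH2Cl2, −78 → 0 °C; then H2O
Reagents that add atoms: boron tribromide, BrB(Br)Br (its B and Br stay only in intermediate 13)
Why: Lewis-acid O-demethylation of the only alkyl aryl ether (diaryl ethers, C–Br and C–I are inert to BBr3), placed after step 4 because a free ring-A phenoxide there would close onto the iodonium-bearing carbon to give a dibenzo-p-dioxin.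

**Step 6**
Reactants: 14 3,5-dibromo-2-[3,4,5-tribromo-2-(4-bromo-2-iodophenoxy)phenoxy]phenol
Product: 16 Bromoiesol B sulfate (3,5-dibromo-2-[3,4,5-tribromo-2-(4-bromo-2-iodophenoxy)phenoxy]phenyl hydrogen sulfate), via pyridinium aryl sulfate 15 (not isolated)
Conditions: SO3·pyridine (5 equiv), pyridine, 50 °C; then Dowex 50W (H+ form), MeOH/H2O, 0 °C; lyophilise
Reagents that add atoms: sulfur trioxide–pyridine complex, [O-]S(=O)(=O)[n+]1ccccc1 (SO3 stays in 16; pyridine only as counter-ion of 15)
Why: O-sulfation of the single phenol with an SO3–amine complex, followed by cation exchange to release the hydrogen sulfate drawn in the target.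

## Compound list

1 | 2,4-dibromo-6-methoxyaniline | COc1cc(Br)cc(Br)c1N | starting material
2 | 2,4-dibromo-6-methoxybenzenediazonium hydrogen sulfate | COc1cc(Br)cc(Br)c1[N+]#N.OS(=O)(=O)[O-] | intermediate
3 | 1,5-dibromo-2-iodo-3-methoxybenzene | COc1cc(Br)cc(Br)c1I | intermediate
4 | 1,5-dibromo-2-(diacetoxy-λ3-iodanyl)-3-methoxybenzene | COc1cc(Br)cc(Br)c1I(OC(C)=O)OC(C)=O | intermediate
5 | 3,4,5-tribromophenol | Oc1cc(Br)c(Br)c(Br)c1 | starting material
6 | 3,4,5-tribromo-2-[(2,4-dibromo-6-methoxyphenyl)iodonio]phenolate | COc1cc(Br)cc(Br)c1[I+]c1c([O-])cc(Br)c(Br)c1Br | intermediate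
7 | 1,2,3-tribromo-5-(2,4-dibromo-6-methoxyphenoxy)-4-iodobenzene | COc1cc(Br)cc(Br)c1Oc1cc(Br)c(Br)c(Br)c1I | intermediate
8 | (5-bromo-2-hydroxyphenyl)boronic acid | OB(O)c1cc(Br)ccc1O | starting material
9 | [2,3,4-tribromo-6-(2,4-dibromo-6-methoxyphenoxy)phenyl](hydroxy)(tosyloxy)-λ3-iodane | COc1cc(Br)cc(Br)c1Oc1cc(Br)c(Br)c(Br)c1I(O)OS(=O)(=O)c1ccc(C)cc1 | intermediate
10 | (5-bromo-2-hydroxyphenyl)[2,3,4-tribromo-6-(2,4-dibromo-6-methoxyphenoxy)phenyl]iodonium tosylate | COc1cc(Br)cc(Br)c1Oc1cc(Br)c(Br)c(Br)c1[I+]c1cc(Br)ccc1O.Cc1ccc(S(=O)(=O)[O-])cc1 | intermediate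
11 | 4-bromo-2-{[2,3,4-tribromo-6-(2,4-dibromo-6-methoxyphenoxy)phenyl]iodonio}phenolate | COc1cc(Br)cc(Br)c1Oc1cc(Br)c(Br)c(Br)c1[I+]c1cc(Br)ccc1[O-] | intermediate
12 | 1,2,3-tribromo-4-(4-bromo-2-iodophenoxy)-5-(2,4-dibromo-6-methoxyphenoxy)benzene | COc1cc(Br)cc(Br)c1Oc1cc(Br)c(Br)c(Br)c1Oc1ccc(Br)cc1I | intermediate
13 | dibromo{3,5-dibromo-2-[3,4,5-tribromo-2-(4-bromo-2-iodophenoxy)phenoxy]phenoxy}borane | BrB(Br)Oc1cc(Br)cc(Br)c1Oc1cc(Br)c(Br)c(Br)c1Oc1ccc(Br)cc1I | intermediate
14 | 3,5-dibromo-2-[3,4,5-tribromo-2-(4-bromo-2-iodophenoxy)phenoxy]phenol | Oc1cc(Br)cc(Br)c1Oc1cc(Br)c(Br)c(Br)c1Oc1ccc(Br)cc1I | intermediate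
15 | pyridinium 3,5-dibromo-2-[3,4,5-tribromo-2-(4-bromo-2-iodophenoxy)phenoxy]phenyl sulfate | [O-]S(=O)(=O)Oc1cc(Br)cc(Br)c1Oc1cc(Br)c(Br)c(Br)c1Oc1ccc(Br)cc1I.c1cc[nH+]cc1 | intermediate
16 | Bromoiesol B sulfate | O=S(=O)(O)Oc1cc(Br)cc(Br)c1Oc1cc(Br)c(Br)c(Br)c1Oc1ccc(Br)cc1I | target

## Count and risks

Total step count: 6. Longest linear sequence: 6 (1 → 3 → 4 → 7 → 12 → 14 → 16); 5 and 8 enter as bought building blocks.

The three steps most likely to fail:

**Step 4.** The free phenol of 8 may be oxidised by the iodine(III) centre of 9 before the C–B bond is substituted, or the crowded iodonium may not form. The fallback sets out from 7 and comes back at 12. Compound 7 is oxidised to 9 as in step 4 and 9 is captured with 1,3,5-trimethoxybenzene to give the isolable salt [2,3,4-tribromo-6-(2,4-dibromo-6-methoxyphenoxy)phenyl](2,4,6-trimethoxyphenyl)iodonium tosylate F3. Separately, 4-bromophenol is iodinated with N-iodosuccinimide/TsOH to give 4-bromo-2-iodophenol F4 (also a catalogue compound). F3 and F4 are then joined by intermolecular metal-free O-arylation (t-BuOK, THF, 40 °C). The electron-rich trimethoxyphenyl group stays on iodine as the dummy ligand and the hindered, brominated ring-B aryl is transferred, giving 12. The iodine of ring C then comes from F4 and not from the relay.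

**Step 3.** 3,4,5-Tribromophenol may be oxidised (quinone-type products) and fail to give the ylide 6, or 6 may decompose without migration. The fallback sets out from 4 and 5 and comes back at 7. Compound 4 is condensed with 1,3,5-trimethoxybenzene and TsOH·H2O (MeCN, rt) to give (2,4-dibromo-6-methoxyphenyl)(2,4,6-trimethoxyphenyl)iodonium tosylate F1. Compound 5 is mono-iodinated at one of its two equivalent ortho positions (N-iodosuccinimide, cat. TsOH, MeCN) to give 3,4,5-tribromo-2-iodophenol F2. Intermolecular O-arylation of F2 with F1 (t-BuOK, THF, 40 °C) transfers the dibromomethoxyphenyl group and gives 7.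

**Step 6.** The hindered, electron-poor phenol may sulfate slowly, and the free hydrogen sulfate may hydrolyse during isolation. The fallback sets out from 14 and comes back at 16. Compound 14 is treated with neopentyl chlorosulfate (Et3N, DMAP, THF, 0 °C → rt) to give the chromatographable diester neopentyl 3,5-dibromo-2-[3,4,5-tribromo-2-(4-bromo-2-iodophenoxy)phenoxy]phenyl sulfate F5. The neopentyl group is removed by SN2 attack of azide (NaN3, DMF, 70 °C) to give sodium 3,5-dibromo-2-[3,4,5-tribromo-2-(4-bromo-2-iodophenoxy)phenoxy]phenyl sulfate F6. Cold acidification (1 M HCl, 0 °C, extraction) then gives 16.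

## Further compounds

F1 | step 3 | (2,4-dibromo-6-methoxyphenyl)(2,4,6-trimethoxyphenyl)iodonium tosylate | COc1cc(Br)cc(Br)c1[I+]c1c(OC)cc(OC)cc1OC.Cc1ccc(S(=O)(=O)[O-])cc1
F2 | step 3 | 3,4,5-tribromo-2-iodophenol | Oc1cc(Br)c(Br)c(Br)c1I
F3 | step 4 | [2,3,4-tribromo-6-(2,4-dibromo-6-methoxyphenoxy)phenyl](2,4,6-trimethoxyphenyl)iodonium tosylate | COc1cc(Br)cc(Br)c1Oc1cc(Br)c(Br)c(Br)c1[I+]c1c(OC)cc(OC)cc1OC.Cc1ccc(S(=O)(=O)[O-])cc1
F4 | step 4 | 4-bromo-2-iodophenol | Oc1ccc(Br)cc1I
F5 | step 6 | neopentyl 3,5-dibromo-2-[3,4,5-tribromo-2-(4-bromo-2-iodophenoxy)phenoxy]phenyl sulfate | CC(C)(C)COS(=O)(=O)Oc1cc(Br)cc(Br)c1Oc1cc(Br)c(Br)c(Br)c1Oc1ccc(Br)cc1I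
F6 | step 6 | sodium 3,5-dibromo-2-[3,4,5-tribromo-2-(4-bromo-2-iodophenoxy)phenoxy]phenyl sulfate | [Na+].[O-]S(=O)(=O)Oc1cc(Br)cc(Br)c1Oc1cc(Br)c(Br)c(Br)c1Oc1ccc(Br)cc1I
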